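**Retrosynthetic overview**
1. Cycloshizukaol A ⇒ two molecules of the (Z)-trienone ester (C15=C4–C5=C6–C7=C11), joined head to tail by a formal [6+6] dimerisation (C15–C11′ and C15′–C11). The twelve-membered ring and both quaternary centres form last, in one operation.
2. Trienone ester ⇒ tertiary acetate 17 (E1cB) ⇒ hydroxy dienone 14 + methyl pyruvate (aldol at C7).
3. Dienone 14 ⇒ six-membered ring by Diels–Alder reaction of Rawal's diene with bicyclic enone 7 (anti to the cyclopropane, sets C10), then methylenation, unmasking and C9 hydroxylation.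
4. Enone 7 ⇒ cyclopropane and five-membered ring together, by intramolecular cyclopropanation of a lithiated epoxide made from (S)-epichlorohydrin and crotylmagnesium chloride.
5. Ring order: cyclopropane + five-membered ring → six-membered ring → twelve-membered ring.

Assumption: lindenane numbering is used for the tricyclic compounds (C1–C3 cyclopropane, C14 = methyl on C10, C15 on C4, C11–C13 on C7; β = face of C14, which also carries the cyclopropane CH2 and the 9-OH of the target), and the target's 9β-OH α-ketol is taken to be the thermodynamic C9 epimer.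

**Step 1**
Reactants: 1 (S)-epichlorohydrin; 2 (E)-but-2-en-1-ylmagnesium chloride (crotylmagnesium chloride)
Product: 3 (2S,4RS)-1-chloro-4-methylhex-5-en-2-ol
Conditions: THF, −40 → 0 °C; aq. NH4Cl
Reagents that add atoms: none
Why: Epoxide opening by an allylic Grignard reagent with allylic transposition (SE2′) at the unsubstituted epoxide carbon places the future C14 methyl on the allylic carbon; the carbinol centre comes unchanged from 1 and the C4 centre is erased in step 3.

**Step 2**
Reactants: 3 (2S,4RS)-1-chloro-4-methylhex-5-en-2-ol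
Product: 5 (1S,2S,5S,4RS)-4-methylbicyclo[3.1.0]hexan-2-ol (OH trans to the cyclopropane CH2), via epoxide 4 (not isolated)
Conditions: lithium 2,2,6,6-tetramethylpiperidide (3 equiv, from the amine and n-BuLi), t-BuOMe, 0 °C → rt; aq. NH4Cl
Reagents that add atoms: none
Why: Hodgson intramolecular cyclopropanation (chlorohydrin closes to the epoxide, trans-α-lithiation gives a carbenoid that adds to the tethered alkene); the carbinol centre directs the addition so that OH ends trans to the cyclopropane, which fixes the absolute configuration of the two ring-fusion carbons (future C1 and C3).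

**Step 3**
Reactants: 5 (1S,2S,5S,4RS)-4-methylbicyclo[3.1.0]hexan-2-ol
Product: 7 (1S,5R)-4-methylbicyclo[3.1.0]hex-3-en-2-one, via saturated ketone 6 (not isolated)
Conditions: IBX (3.5 equiv), DMSO, 25 °C then 75 °C
Reagents that add atoms: none
Why: IBX alcohol oxidation followed by IBX dehydrogenation of the ketone (Nicolaou desaturation); only the C3–C4 bond can be desaturated because the other α-carbon is a cyclopropane bridgehead, and this removes the C4 epimer mixture.

**Step 4**
Reactants: 7 (1S,5R)-4-methylbicyclo[3.1.0]hex-3-en-2-one; 8 (E)-3-(tert-butyldimethylsilyloxy)-N,N-dimethylbuta-1,3-dien-1-amine (Rawal's diene)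
Product: 9 6α-(dimethylamino)-8-(tert-butyldimethylsilyloxy)-11,12,13,15-tetranor-5β-linden-7-en-4-one
Conditions: 8 (2 equiv), PhMe, 80 °C, sealed tube
Reagents that add atoms: none
Why: Diels–Alder reaction of an aminosiloxy diene (possibly stepwise Michael/Mannich on this strained enone): the nucleophilic CH2 terminus bonds to the β-carbon and the diene approaches the face opposite the cyclopropane CH2, which sets the C10 quaternary centre with C14 cis to the cyclopropane methylene; the C5 and C6 centres are removed in step 5.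

**Step 5**
Reactants: 9 6α-(dimethylamino)-8-(tert-butyldimethylsilyloxy)-11,12,13,15-tetranor-5β-linden-7-en-4-one
Product: 12 11,12,13-trinorlindena-4,6-dien-8-one, via methylenated adduct 10 (not isolated), via exo-methylene enone 11 (not isolated)
Conditions: Ph3PCH3Br, KOtBu, THF, 0 °C → rt; then aq. HF, MeCN, 0 °C; then DBU (0.2 equiv), CH2Cl2, rt
Reagents that add atoms: methyltriphenylphosphonium bromide, C[P+](c1ccccc1)(c1ccccc1)c1ccccc1.[Br-]
Why: Wittig methylenation of the only ketone, then acid hydrolysis of the silyl enol ether with β-elimination of dimethylamine (the usual unmasking of Rawal adducts) and base isomerisation of the exocyclic alkene into the linearly conjugated, thermodynamically preferred dienone; no new stereocentre is formed and C5 and C6 become sp2.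

**Step 6**
Reactants: 12 11,12,13-trinorlindena-4,6-dien-8-one
Product: 14 9β-hydroxy-11,12,13-trinorlindena-4,6-dien-8-one, via 9α-hydroxy epimer 13 (not isolated)
Conditions: KN(SiMe3)2, THF, −78 °C; 2-(phenylsulfonyl)-3-phenyloxaziridine, −78 °C; AcOH; then DBU (0.2 equiv), CH2Cl2, rt, argon
Reagents that add atoms: 2-(phenylsulfonyl)-3-phenyloxaziridine, O=S(=O)(N1OC1c1ccccc1)c1ccccc1
Why: Kinetic α′-enolate formation and Davis oxaziridine hydroxylation, which attacks anti to the axial C14 methyl and gives mainly the 9α-alcohol; amine-mediated enediol equilibration then delivers the pseudo-equatorial 9β-OH (cis to C14, hydrogen-bonded to the C8 carbonyl).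

**Step 7**
Reactants: 14 9β-hydroxy-11,12,13-trinorlindena-4,6-dien-8-one; 15 methyl pyruvate
Product: 17 methyl 9β,11-diacetoxy-8-oxolindena-4(15),5-dien-12-oate (C7/C11 epimers), via aldol diol 16 (not isolated)
Conditions: LiN(iPr)2 (2.3 equiv), THF, −78 → −40 °C; 15, −78 °C; Ac2O (3 equiv), −78 → −40 °C; pH 7 buffer, cold
Reagents that add atoms: acetic anhydride, CC(=O)OC(C)=O
Why: Aldol addition of a lithium trienolate: after O–H deprotonation the second equivalent removes a C15 proton (the α′ C9–H sits next to the alkoxide), the extended enolate reacts at its α-carbon C7 with the activated ketone of 15 under kinetic control, and both alkoxides are acetylated in situ; the new C7 and C11 centres are mixtures and are both erased in step 8.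

**Step 8**
Reactants: 17 methyl 9β,11-diacetoxy-8-oxolindena-4(15),5-dien-12-oate (first molecule); 17 methyl 9β,11-diacetoxy-8-oxolindena-4(15),5-dien-12-oate (second molecule)
Product: 20 cycloshizukaol A, via (Z)-trienone ester 18 (not isolated), via dimer diacetate 19 (not isolated)
Conditions: LiN(SiMe3)2 (1.05 equiv per 17), THF, −78 → 0 °C; then 45 °C, 0.3 M in 17, 12 h; then K2CO3 (0.3 equiv), MeOH, 0 °C → rt
Reagents that add atoms: none
Why: Proposed new method: this step is a homodimerisation in which two molecules of 17 give one molecule of 20 (2 × 17 → 2 × 18 + 2 LiOAc; 2 × 18 → 19; 19 + 2 MeOH → 20 + 2 MeOAc); E1cB loss of acetate from the C7 lithium enolate, in which lithium bridges the enolate oxygen and the ester carbonyl (and the smaller CO2Me rather than CH3 sits next to the enolate oxygen), should give the (Z)-trienone ester 18 with CO2Me cis to C8=O, and two molecules of 18 then join head to tail in a stepwise polar formal [6+6] cycloaddition in which the diene terminus C15 (donor, cation stabilised as allyl and cyclopropylcarbinyl) adds to C11′ (β-carbon of the C8′ enone) and the resulting trienolate closes C15′→C11, both bonds forming on the open α faces (the β faces carry C14, the cyclopropane CH2 and the 9-acetate), which from the Z-alkene gives the (11R,11′R) quaternary centres; the closest known reactions are the formal [6+6] dimerisations of p-xylylenes and 2,5-dimethylene-2,5-dihydrofurans to [2.2]cyclophanes and the thermal [4+2] dimerisations of this class of lindenane trienes, and mild methanolysis finally removes both acetates and leaves the equatorial 9β-OH.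

**Compound list**
1 | (S)-epichlorohydrin | ClC[C@@H]1CO1 | starting material
2 | (E)-but-2-en-1-ylmagnesium chloride (crotylmagnesium chloride) | C/C=C/C[Mg]Cl | starting material
3 | (2S,4RS)-1-chloro-4-methylhex-5-en-2-ol | ClC[C@@H](O)CC(C)C=C | intermediate
4 | (2S)-2-(2-methylbut-3-en-1-yl)oxirane (epimers at the methyl-bearing carbon) | C=CC(C)C[C@H]1CO1 | intermediate
5 | (1S,2S,5S,4RS)-4-methylbicyclo[3.1.0]hexan-2-ol, OH trans to the cyclopropane CH2 | O[C@H]1CC(C)[C@@H]2C[C@H]12 | intermediate
6 | (1S,5S,4RS)-4-methylbicyclo[3.1.0]hexan-2-one | O=C1CC(C)[C@@H]2C[C@H]12 | intermediate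
7 | (1S,5R)-4-methylbicyclo[3.1.0]hex-3-en-2-one | O=C1C=C(C)[C@@H]2C[C@H]12 | intermediate
8 | (E)-3-(tert-butyldimethylsilyloxy)-N,N-dimethylbuta-1,3-dien-1-amine (Rawal's diene) | CN(C)/C=C/C(=C)O[Si](C)(C)C(C)(C)C | starting material
9 | 6α-(dimethylamino)-8-(tert-butyldimethylsilyloxy)-11,12,13,15-tetranor-5β-linden-7-en-4-one (5β-H, 10β-CH3, cyclopropane CH2 β) | O=C1[C@H]2[C@@H](N(C)C)C=C(O[Si](C)(C)C(C)(C)C)C[C@@]2(C)[C@@H]3C[C@H]13 | intermediate
10 | 6α-(dimethylamino)-8-(tert-butyldimethylsilyloxy)-11,12,13-trinor-5β-lindena-4(15),7-diene | C=C1[C@H]2[C@@H](N(C)C)C=C(O[Si](C)(C)C(C)(C)C)C[C@@]2(C)[C@@H]3C[C@H]13 | intermediate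
11 | 11,12,13-trinor-5β-lindena-4(15),6-dien-8-one | C=C1[C@H]2C=CC(=O)C[C@@]2(C)[C@@H]3C[C@H]13 | intermediate
12 | 11,12,13-trinorlindena-4,6-dien-8-one | CC1=C2C=CC(=O)C[C@@]2(C)[C@@H]3C[C@H]13 | intermediate
13 | 9α-hydroxy-11,12,13-trinorlindena-4,6-dien-8-one | CC1=C2C=CC(=O)[C@@H](O)[C@@]2(C)[C@@H]3C[C@H]13 | intermediate
14 | 9β-hydroxy-11,12,13-trinorlindena-4,6-dien-8-one (OH cis to C14) | CC1=C2C=CC(=O)[C@H](O)[C@@]2(C)[C@@H]3C[C@H]13 | intermediate
15 | methyl pyruvate | CC(=O)C(=O)OC | starting material
16 | methyl 9β,11-dihydroxy-8-oxolindena-4(15),5-dien-12-oate (C7/C11 epimers) | C=C1C2=CC(C(C)(O)C(=O)OC)C(=O)[C@H](O)[C@@]2(C)[C@@H]3C[C@H]13 | intermediate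
17 | methyl 9β,11-diacetoxy-8-oxolindena-4(15),5-dien-12-oate (C7/C11 epimers) | C=C1C2=CC(C(C)(OC(C)=O)C(=O)OC)C(=O)[C@H](OC(C)=O)[C@@]2(C)[C@@H]3C[C@H]13 | intermediate
18 | methyl (7(11)Z)-9β-acetoxy-8-oxolindena-4(15),5,7(11)-trien-12-oate (CO2Me cis to C8=O) | C=C1C2=C/C(=C(\C)C(=O)OC)C(=O)[C@H](OC(C)=O)[C@@]2(C)[C@@H]3C[C@H]13 | intermediate
19 | cycloshizukaol A 9,9′-diacetate (11R,11′R), formed from two molecules of 18 | COC(=O)[C@]1(C)CC2=C3C=C(C(=O)[C@H](OC(C)=O)[C@@]3(C)[C@@H]3C[C@H]23)[C@](C)(C(=O)OC)CC2=C3C=C1C(=O)[C@H](OC(C)=O)[C@@]3(C)[C@@H]1C[C@H]21 | intermediate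
20 | cycloshizukaol A | COC(=O)[C@]1(C)CC2=C3C=C(C(=O)[C@H](O)[C@@]3(C)[C@@H]3C[C@H]23)[C@](C)(C(=O)OC)CC2=C3C=C1C(=O)[C@H](O)[C@@]3(C)[C@@H]1C[C@H]21 | target

**Totals**
Total step count: 8. Longest linear sequence: 8 steps (1 → 20; 8 and 15 are purchased; step 8 consumes two molecules of 17 per molecule of 20).

**Steps most likely to fail**

Step 8 (kinetic Z-selective elimination and head-to-tail dimerisation; the (E)-triene, [4+2] dimers or oligomers could form instead). Fallback: lock the alkene geometry in a ring before the dimerisation. Setting out from 14, the dianion aldol of step 7 is run with allyl pyruvate and quenched without acetylation to give allyl 9β,11-dihydroxy-8-oxolindena-4(15),5-dien-12-oate F1. Pd(PPh3)4 and morpholine remove the allyl group to give the hydroxy acid F2. Warming F2 in Ac2O/NaOAc dehydrates it and closes the acid onto C8, which only the (Z)-acid can do while the (E)-acid is returned by reversible acetate addition, giving 8,9β-diacetoxylindena-4(15),5,7(11)-trien-8,12-olide F3. K2CO3/MeOH and then MeI open F3 to methyl (7(11)Z)-9β-hydroxy-8-oxolindena-4(15),5,7(11)-trien-12-oate F4, two molecules of which dimerise on warming in toluene. The fallback comes back to the route at 20.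

Step 4 (cycloaddition onto a β,β-disubstituted enone may be too slow). Fallback: anionic annulation in place of the cycloaddition. Setting out from 7, the lithium dienolate of (E)-4-methoxybut-3-en-2-one (LiN(iPr)2, THF, −78 °C) adds to C10 anti to the cyclopropane, the C5 enolate so formed closes on the β-methoxy enone with loss of methoxide, and work-up gives 11,12,13,15-tetranor-5β-linden-6-ene-4,8-dione F5. TBSOTf/Et3N silylates the more basic and less hindered enone oxygen with loss of H5 to give 8-(tert-butyldimethylsilyloxy)-11,12,13,15-tetranorlindena-5,7-dien-4-one F6. MeLi/CeCl3 adds to the C4 carbonyl to give the tertiary alcohol F7, and dilute HCl effects enol ether hydrolysis with allylic transposition (Stork–Danheiser type) to the dienone 12, where the fallback comes back to the route.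

Step 7 (the second deprotonation may occur at C9 instead of C15, and the β-acetoxy ketone may eliminate early). Fallback: fix the enolate regiochemistry through an isolated silyl trienol ether. Setting out from 14, TESOTf/Et3N gives 8,9β-bis(triethylsilyloxy)-11,12,13-trinorlindena-4(15),5,7-triene F8. MeLi cleaves only the enol silyl ether to the lithium trienolate, which is treated with 15 and then Ac2O to give methyl 11-acetoxy-8-oxo-9β-(triethylsilyloxy)lindena-4(15),5-dien-12-oate F9. LiN(SiMe3)2 gives the (Z)-trienone ester triethylsilyl ether F10, and warming joins two molecules of it to give cycloshizukaol A 9,9′-bis(triethylsilyl) ether F11. HF·pyridine removes the silyl groups and the fallback comes back to the route at 20.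

**Further compounds**
F1 | step 8 | allyl 9β,11-dihydroxy-8-oxolindena-4(15),5-dien-12-oate (C7/C11 epimers) | C=C1C2=CC(C(C)(O)C(=O)OCC=C)C(=O)[C@H](O)[C@@]2(C)[C@@H]3C[C@H]13
F2 | step 8 | 9β,11-dihydroxy-8-oxolindena-4(15),5-dien-12-oic acid (C7/C11 epimers) | C=C1C2=CC(C(C)(O)C(=O)O)C(=O)[C@H](O)[C@@]2(C)[C@@H]3C[C@H]13
F3 | step 8 | 8,9β-diacetoxylindena-4(15),5,7(11)-trien-8,12-olide (C8 epimers) | C=C1C2=CC3=C(C)C(=O)OC3(OC(C)=O)[C@H](OC(C)=O)[C@@]2(C)[C@@H]4C[C@H]14
F4 | step 8 | methyl (7(11)Z)-9β-hydroxy-8-oxolindena-4(15),5,7(11)-trien-12-oate | C=C1C2=C/C(=C(\C)C(=O)OC)C(=O)[C@H](O)[C@@]2(C)[C@@H]3C[C@H]13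
F5 | step 4 | 11,12,13,15-tetranor-5β-linden-6-ene-4,8-dione | O=C1[C@H]2C=CC(=O)C[C@@]2(C)[C@@H]3C[C@H]13
F6 | step 4 | 8-(tert-butyldimethylsilyloxy)-11,12,13,15-tetranorlindena-5,7-dien-4-one | O=C1C2=CC=C(O[Si](C)(C)C(C)(C)C)C[C@@]2(C)[C@@H]3C[C@H]13
F7 | step 4 | 8-(tert-butyldimethylsilyloxy)-11,12,13-trinorlindena-5,7-dien-4-ol (C4 epimers) | CC1(O)C2=CC=C(O[Si](C)(C)C(C)(C)C)C[C@@]2(C)[C@@H]3C[C@H]13
F8 | step 7 | 8,9β-bis(triethylsilyloxy)-11,12,13-trinorlindena-4(15),5,7-triene | C=C1C2=CC=C(O[Si](CC)(CC)CC)[C@H](O[Si](CC)(CC)CC)[C@@]2(C)[C@@H]3C[C@H]13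
F9 | step 7 | methyl 11-acetoxy-8-oxo-9β-(triethylsilyloxy)lindena-4(15),5-dien-12-oate (C7/C11 epimers) | C=C1C2=CC(C(C)(OC(C)=O)C(=O)OC)C(=O)[C@H](O[Si](CC)(CC)CC)[C@@]2(C)[C@@H]3C[C@H]13
F10 | step 7 | methyl (7(11)Z)-8-oxo-9β-(triethylsilyloxy)lindena-4(15),5,7(11)-trien-12-oate | C=C1C2=C/C(=C(\C)C(=O)OC)C(=O)[C@H](O[Si](CC)(CC)CC)[C@@]2(C)[C@@H]3C[C@H]13
F11 | step 7 | cycloshizukaol A 9,9′-bis(triethylsilyl) ether | COC(=O)[C@]1(C)CC2=C3C=C(C(=O)[C@H](O[Si](CC)(CC)CC)[C@@]3(C)[C@@H]3C[C@H]23)[C@](C)(C(=O)OC)CC2=C3C=C1C(=O)[C@H](O[Si](CC)(CC)CC)[C@@]3(C)[C@@H]1C[C@H]21
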